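Chroman-type locants are used: O1, C2–C4, C4a, C5–C8, C8a; the side-chain carbinol is C1′ with O1′. The carbocycle C4a–C8a carries oxygen at C8a (ketal), C5 (hemiketal) and C6 (carbinol), with C8a para to C6, so it is a reduced 6-hydroxychroman ring. The route rests on disconnecting the dioxolane bond C8a–O1′ back to that arene. Iodine(III) oxidation of the C6 phenol lets O1′ add to C8a, which already bears O1: one operation closes the dioxolane, completes the 6,8-dioxabicyclo[3.2.1]octane ketal with its stereocentre and leaves a dienone for reduction and hydration. The precursor is the flat pyranone-fused 6-hydroxychroman with a free (S)-1-hydroxyheptyl group at C2.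

Key step: step 10

Remarks
- Locants: pyranone atoms are C2″–C6″ (C3″ bonded to C4; C4″ bonded to O5, the oxygen on C5). Compounds 6–10 use 1,3-benzodioxole locants.
- Assumption: the sense of induction in step 2 is fixed by the choice of ligand enantiomer; it would be checked on 3 (Mosher ester) and the antipodal ligand used if needed.
- Design: the chroman is closed before the pyranone is attached. C4 is then formed under control of the ring, and the pyranone hydroxyl never competes with the phenol for the epoxide.
- Design: the catechol is carried as an isopropylidene ketal, so the late tricycle needs only aqueous acid and no Lewis-acid ether cleavage.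

Step 1
Reactants: 1 dec-3-yn-1-ol
Product: 2 (Z)-dec-3-en-1-ol
Conditions: H2 (1 atm), Lindlar catalyst, quinoline, EtOAc, rt
Reagents that add atoms: none
Why: Lindlar semihydrogenation adds H2 syn on the poisoned Pd surface and stops at the Z-alkene, the geometry the cis-epoxide needs.

Step 2
Reactants: 2 (Z)-dec-3-en-1-ol
Product: 3 2-[(2R,3S)-3-hexyloxiran-2-yl]ethan-1-ol
Conditions: VO(Oi-Pr)3 (2 mol%), chiral C2-symmetric bis-hydroxamic acid ligand (4 mol%), cumene hydroperoxide, toluene, rt
Reagents that add atoms: cumene hydroperoxide, CC(C)(OO)c1ccccc1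
Why: Vanadium/bis-hydroxamic acid catalysed asymmetric epoxidation of homoallylic alcohols (Yamamoto type) delivers the peroxide oxygen from the alkoxide-bound metal to one enantioface of the Z-alkene; the addition is stereospecific (cis), so both oxirane centres (2R,3S) are set by the ligand.

Step 3
Reactants: 3 2-[(2R,3S)-3-hexyloxiran-2-yl]ethan-1-ol
Product: 4 2-[(2R,3S)-3-hexyloxiran-2-yl]acetaldehyde
Conditions: Dess–Martin periodinane, NaHCO3, CH2Cl2, 0 °C; used crude at once
Reagents that add atoms: none
Why: Buffered Dess–Martin oxidation is neutral, so the primary alcohol becomes the aldehyde without opening or β-elimination of the epoxide, and no stereocentre is touched.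

Step 4
Reactants: 5 benzene-1,2,4-triol
Product: 6 2,2-dimethyl-1,3-benzodioxol-5-ol
Conditions: 2,2-dimethoxypropane, TsOH (cat.), toluene, reflux under Ar, MeOH distilled off
Reagents that add atoms: 2,2-dimethoxypropane, COC(C)(C)OC
Why: Acid-catalysed transketalisation can form a cyclic isopropylidene ketal only on the vicinal (catechol) pair of hydroxyls, which leaves the third hydroxyl free.

Step 5
Reactants: 6 2,2-dimethyl-1,3-benzodioxol-5-ol
Product: 7 2,2-dimethyl-5-{[2-(trimethylsilyl)ethoxy]methoxy}-1,3-benzodioxole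
Conditions: SEMCl, i-Pr2NEt, CH2Cl2, 0 °C → rt
Reagents that add atoms: 2-(trimethylsilyl)ethoxymethyl chloride, C[Si](C)(C)CCOCCl
Why: Williamson-type O-alkylation gives an acetal ether that directs ortho-lithiation and, unlike a MOM ether, is removed by fluoride under basic conditions.

Step 6
Reactants: 7 2,2-dimethyl-5-{[2-(trimethylsilyl)ethoxy]methoxy}-1,3-benzodioxole; 4 2-[(2R,3S)-3-hexyloxiran-2-yl]acetaldehyde
Product: 9 1-[2,2-dimethyl-5-(SEM-oxy)-1,3-benzodioxol-4-yl]-2-[(2R,3S)-3-hexyloxiran-2-yl]ethan-1-ol (both carbinol epimers), via C4-aryllithium 8 (not isolated)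
Conditions: n-BuLi, THF, 0 °C; then −78 °C, 4; then H2O
Reagents that add atoms: none
Why: Directed ortho-metalation occurs at C4, the only position flanked by two coordinating oxygens, and the aryllithium adds to the aldehyde at −78 °C faster than it enolises it; the new carbinol centre forms unselectively, which is harmless because it is ionised in step 8.

Step 7
Reactants: 9 1-[2,2-dimethyl-5-(SEM-oxy)-1,3-benzodioxol-4-yl]-2-[(2R,3S)-3-hexyloxiran-2-yl]ethan-1-ol
Product: 11 (2S)-2-[(1S)-1-hydroxyheptyl]-5,6-(isopropylidenedioxy)chroman-4-ol (C4 epimers), via free phenol epoxide 10 (not isolated)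
Conditions: TBAF (4 equiv), THF/DMPU, 65 °C; H2O work-up
Reagents that add atoms: none
Why: Fluoride cleaves the aryl SEM ether (attack at silicon, loss of ethene and formaldehyde) and the phenoxide opens the epoxide by 6-exo-tet SN2 attack at the proximal carbon, so C2 forms with inversion (S) while C1′ keeps its configuration (S) and the base-stable benzylic alcohol and ketal are untouched.

Step 8
Reactants: 11 (2S)-2-[(1S)-1-hydroxyheptyl]-5,6-(isopropylidenedioxy)chroman-4-ol; 12 4-hydroxy-6-methyl-2H-pyran-2-one
Product: 13 (2S,4R)-2-[(1S)-1-hydroxyheptyl]-4-(4-hydroxy-6-methyl-2-oxo-2H-pyran-3-yl)-5,6-(isopropylidenedioxy)chroman (2,4-trans)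
Conditions: 12 (1.5 equiv), TsOH·H2O (10 mol%), MeCN, −20 → 0 °C
Reagents that add atoms: none
Why: Acid ionises the 4-ol to a benzylic cation stabilised by O1 and the C5 oxygen, which alkylates C3″ of the pyranone (SN1 Friedel–Crafts-type C-benzylation of a vinylogous acid); the nucleophile enters pseudo-axially anti to the pseudo-equatorial C2 side chain, a preference reinforced by peri strain with the C5 oxygen and by shielding of the syn face by the C1′ hydroxyl, which should give the 2,4-trans (4R) isomer.

Step 9
Reactants: 13 (2S,4R)-2-[(1S)-1-hydroxyheptyl]-4-(4-hydroxy-6-methyl-2-oxo-2H-pyran-3-yl)-5,6-(isopropylidenedioxy)chroman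
Product: 15 (2S,4R)-pyranone-fused 6-hydroxychroman (C4 bonded to C3″ and O5 bonded to C4″ of the 6″-methyl-2″-pyranone; (1S)-1-hydroxyheptyl at C2 trans to the C4–C3″ bond; free C6 phenol), via catechol 14 (not isolated)
Conditions: 1 M HCl, THF/H2O, 50 °C, Ar; evaporate; TsOH·H2O (20 mol%), toluene, 90 °C, 4 Å MS
Reagents that add atoms: none
Why: Aqueous acid hydrolyses the aryl isopropylidene ketal, and O5–H, the only hydroxyl within reach, then condenses with the vinylogous acid carbon C4″ (acid-catalysed cyclodehydration by addition–elimination) to close the 4H-pyran without touching a stereocentre.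

Step 10
Reactants: 15 (2S,4R)-pyranone-fused 6-hydroxychroman
Product: 16 (1′S,2S,4R,8aR)-quinone monoketal dienone (C8a bonded to O1 and O1′; dioxolane O1–C2–C1′–O1′–C8a; C7=C8–C6(=O)–C5(O5)=C4a)
Conditions: PhI(OAc)2 (1.1 equiv), NaHCO3, HFIP/CH2Cl2, 0 °C
Reagents that add atoms: none
Why: Ligand exchange of the C6 phenol on iodine(III) and loss of PhI and acetate give a phenoxenium ion whose charge sits mainly on C8a as an O1-stabilised oxocarbenium; O1′–H adds there and loses its proton. The closest known reaction is the iodine(III) oxidation of para-alkoxyphenols (6-hydroxychromans of the tocopherol type) to quinone monoketals with alcohol capture at the alkoxy-bearing carbon. The one ring closed is the dioxolane, a five-membered closure onto a cationic carbon: 5-exo with respect to the ring C8a=C8 π-bond and, counted on the C8a=O1+ resonance form, the 5-endo closure common to every dioxolane ketalisation. The new stereocentre C8a (R) is controlled by C2, because the two-atom tether lets O1′ reach only the face of C8a syn to the C2–C1′ bond, the side chain being held pseudo-axial by the in-plane C4–C3″ bond. The step needs para over ortho attack and phenol oxidation over hydride loss from the doubly activated C4–H. The first is secured because O1′ cannot span to C5 or C7 and no external nucleophile is present; the second by fast ligand exchange at the free phenol at 0 °C with one equivalent of oxidant.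

Step 11
Reactants: 16 (1′S,2S,4R,8aR)-quinone monoketal dienone
Product: 17 (1′S,2S,4R,8aR)-enone (16 with C7–C8 saturated; C6(=O)–C5(O5)=C4a retained)
Conditions: H2 (1 atm), RhCl(PPh3)3 (10 mol%), benzene/EtOH, rt
Reagents that add atoms: none
Why: Homogeneous hydrogenation with Wilkinson's catalyst reduces the cis-disubstituted C7=C8 bond of a cross-conjugated dienone and leaves the tetrasubstituted C4a=C5 bond, as in the Δ1-selective reduction of steroidal 1,4-dien-3-ones, without hydrogenolysis of the allylic ketal or reduction of the pyranone.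

Step 12
Reactants: 17 (1′S,2S,4R,8aR)-enone
Product: 19 (1′S,2S,4R,4aS,5S,8aR)-α-hydroxy ketone hemiketal (C4a–H cis to O1′; C5–OH trans to C4a–H; C6 ketone), via C5 hydroperoxide 18 (not isolated)
Conditions: Mn(dpm)3 (10 mol%), PhSiH3, O2 (1 atm), i-PrOH/CH2Cl2, 0 °C → rt; then P(OEt)3
Reagents that add atoms: dioxygen, O=O
Why: In this Mukaiyama-type HAT reductive α-hydroxylation of an enone the manganese hydride transfers H to the β-carbon C4a from the face bearing O1′ and C4–H (the other face is covered by C3 and O1 of the bicyclic ketal), the captodative C5 radical captures O2 anti to the new axial C4a–H, and phosphite reduces the hydroperoxide to the hemiketal, whose trans-fused, axial-OH form is also the one favoured by ring–chain equilibration.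

Step 13
Reactants: 19 (1′S,2S,4R,4aS,5S,8aR)-α-hydroxy ketone hemiketal
Product: 20 Trichopsistide B (1′S,2S,4R,4aS,5S,6R,8aR)
Conditions: Me4NBH(OAc)3, MeCN/AcOH, −20 → 0 °C
Reagents that add atoms: none
Why: Hydroxyl-directed triacetoxyborohydride reduction (Evans–Saksena type) binds boron to the C5 hemiketal hydroxyl and delivers hydride to the same face of the C6 ketone, which sets C6 (R) with its hydroxyl trans to the C5 hydroxyl, while the lactone and ketals are inert to this mild hydride.

Compound list
1 | dec-3-yn-1-ol | OCCC#CCCCCCC | starting material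
2 | (Z)-dec-3-en-1-ol | OCC/C=C\CCCCCC | intermediate
3 | 2-[(2R,3S)-3-hexyloxiran-2-yl]ethan-1-ol | OCC[C@H]1O[C@H]1CCCCCC | intermediate
4 | 2-[(2R,3S)-3-hexyloxiran-2-yl]acetaldehyde | O=CC[C@H]1O[C@H]1CCCCCC | intermediate
5 | benzene-1,2,4-triol | Oc1ccc(O)c(O)c1 | starting material
6 | 2,2-dimethyl-1,3-benzodioxol-5-ol | CC1(C)Oc2ccc(O)cc2O1 | intermediate
7 | 2,2-dimethyl-5-{[2-(trimethylsilyl)ethoxy]methoxy}-1,3-benzodioxole | CC1(C)Oc2ccc(OCOCC[Si](C)(C)C)cc2O1 | intermediate
8 | 4-lithio derivative of 7 (not isolated) | [Li]c1c(OCOCC[Si](C)(C)C)ccc2OC(C)(C)Oc12 | intermediate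
9 | 1-[2,2-dimethyl-5-(SEM-oxy)-1,3-benzodioxol-4-yl]-2-[(2R,3S)-3-hexyloxiran-2-yl]ethan-1-ol, carbinol epimers | CCCCCC[C@@H]1O[C@@H]1CC(O)c1c(OCOCC[Si](C)(C)C)ccc2OC(C)(C)Oc12 | intermediate
10 | 1-(5-hydroxy-2,2-dimethyl-1,3-benzodioxol-4-yl)-2-[(2R,3S)-3-hexyloxiran-2-yl]ethan-1-ol (not isolated) | CCCCCC[C@@H]1O[C@@H]1CC(O)c1c(O)ccc2OC(C)(C)Oc12 | intermediate
11 | (2S)-2-[(1S)-1-hydroxyheptyl]-5,6-(isopropylidenedioxy)chroman-4-ol, C4 epimers | CCCCCC[C@H](O)[C@@H]1CC(O)c2c(O1)ccc1OC(C)(C)Oc21 | intermediate
12 | 4-hydroxy-6-methyl-2H-pyran-2-one | Cc1cc(O)cc(=O)o1 | starting material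
13 | (2S,4R)-2-[(1S)-1-hydroxyheptyl]-4-(4-hydroxy-6-methyl-2-oxo-2H-pyran-3-yl)-5,6-(isopropylidenedioxy)chroman | CCCCCC[C@H](O)[C@@H]1C[C@@H](c2c(O)cc(C)oc2=O)c2c(O1)ccc1OC(C)(C)Oc21 | intermediate
14 | (2S,4R)-2-[(1S)-1-hydroxyheptyl]-4-(4-hydroxy-6-methyl-2-oxo-2H-pyran-3-yl)chroman-5,6-diol (not isolated) | CCCCCC[C@H](O)[C@@H]1C[C@@H](c2c(O)cc(C)oc2=O)c2c(O1)ccc(O)c2O | intermediate
15 | (2S,4R)-pyranone-fused 6-hydroxychroman with (1S)-1-hydroxyheptyl at C2 (key-step precursor) | CCCCCC[C@H](O)[C@@H]1C[C@@H]2c3c(O1)ccc(O)c3Oc4cc(C)oc(=O)c42 | intermediate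
16 | (1′S,2S,4R,8aR)-quinone monoketal dienone (key-step product) | CCCCCC[C@@H]1O[C@]23C=CC(=O)C4=C3[C@@H](C[C@@H]1O2)c3c(O4)cc(C)oc3=O | intermediate
17 | (1′S,2S,4R,8aR)-7,8-dihydro enone | CCCCCC[C@@H]1O[C@]23CCC(=O)C4=C3[C@@H](C[C@@H]1O2)c3c(O4)cc(C)oc3=O | intermediate
18 | (1′S,2S,4R,4aR,5R,8aR)-C5 hydroperoxide of the C6 ketone (not isolated) | CCCCCC[C@@H]1O[C@]23CCC(=O)[C@@]4(OO)Oc5cc(C)oc(=O)c5[C@H](C[C@@H]1O2)[C@H]34 | intermediate
19 | (1′S,2S,4R,4aS,5S,8aR)-C5 hemiketal C6 ketone | CCCCCC[C@@H]1O[C@]23CCC(=O)[C@@]4(O)Oc5cc(C)oc(=O)c5[C@H](C[C@@H]1O2)[C@H]34 | intermediate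
20 | Trichopsistide B | CCCCCC[C@@H]1O[C@]23CC[C@@H](O)[C@@]4(O)Oc5cc(C)oc(=O)c5[C@H](C[C@@H]1O2)[C@H]34 | target

Total step count: 13
Longest linear sequence: 11 steps (1 → 20 through steps 1–3 and 6–13)

Steps most likely to fail

Step 12. Hydrogen-atom transfer to the hindered, tetrasubstituted and donor-substituted C4a=C5 bond may be slow, hydrogen may be delivered to the wrong face of C4a, or the C5 radical may be reduced before it captures oxygen. The fallback replaces the radical step by a polar one and sets out from 17. Copper hydride from Cu(OAc)2·H2O and 1,2-bis(diphenylphosphino)benzene with PhMe2SiH in toluene should add hydride to C4a and silylate the enolate, giving the dimethylphenylsilyl enol ether F1. Rubottom oxidation of F1 with dimethyldioxirane (acetone/CH2Cl2, −78 → 0 °C) and a mild aqueous acid work-up should then give the hemiketal, returning to the route at 19.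

Step 10. The cation may lose hydride from the doubly activated C4–H instead of being captured, adventitious water may open it to a p-quinone, or the side chain may not reach C8a fast enough in the reactive conformation. The fallback separates oxidation from ring closure and sets out from 15. PhI(OAc)2 in methanol should give the 8a-methoxy mixed quinone monoketal F2 by solvent capture, which does not depend on the side-chain conformation. PPTS in benzene at 60 °C with removal of methanol should then exchange the methoxy group for O1′ under thermodynamic control, returning to the route at 16.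

Step 6. The aryllithium may enolise the β,γ-epoxy aldehyde, which is followed by β-elimination with opening of the epoxide, so conversion to the adduct may be poor. The fallback avoids the aldehyde and sets out from 3 and 7. Appel iodination of 3 (I2, PPh3, imidazole) should give (2S,3R)-2-hexyl-3-(2-iodoethyl)oxirane F3. The aryllithium 8 made from 7 is alkylated with F3 (THF/DMPU, −78 → 0 °C) to the arylethyl epoxide F4. TBAF as in step 7 should close the 4-unsubstituted chroman F5. DDQ in wet CH2Cl2 should then hydroxylate the oxygen-activated benzylic C4–H, returning to the route at 11 (any internal C4–O1′ ether formed ionises equally in step 8).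

Further compounds
F1 | step 12 | (1′S,2S,4R,4aS,8aR)-C6 dimethylphenylsilyl enol ether (C5=C6, H on C4a) | CCCCCC[C@@H]1O[C@]23CCC(O[Si](C)(C)c4ccccc4)=C4Oc5cc(C)oc(=O)c5[C@H](C[C@@H]1O2)[C@H]34
F2 | step 10 | 8a-methoxy mixed quinone monoketal of 15 (C8a epimers, free C1′ hydroxyl) | CCCCCC[C@H](O)[C@@H]1C[C@@H]2C3=C(Oc4cc(C)oc(=O)c42)C(=O)C=CC3(OC)O1
F3 | step 6 | (2S,3R)-2-hexyl-3-(2-iodoethyl)oxirane | CCCCCC[C@@H]1O[C@@H]1CCI
F4 | step 6 | 4-{2-[(2R,3S)-3-hexyloxiran-2-yl]ethyl}-2,2-dimethyl-5-(SEM-oxy)-1,3-benzodioxole | CCCCCC[C@@H]1O[C@@H]1CCc1c(OCOCC[Si](C)(C)C)ccc2OC(C)(C)Oc12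
F5 | step 6 | (2S)-2-[(1S)-1-hydroxyheptyl]-5,6-(isopropylidenedioxy)chroman | CCCCCC[C@H](O)[C@@H]1CCc2c(O1)ccc1OC(C)(C)Oc21
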